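Locants: ring B carries phthalide numbering (C1 lactone C=O, C3 lactol carbon, C4 ether oxygen, C5 ester oxygen, C6 CH2OAc, C7 OH); ring A carries primed locants (C1′ depsidone C=O, C2′ O-aryl, C3′ CHO, C4′ OH, C5′ H, C6′ CH3).
Retrosynthesis, in order: the three allyl carbonate masks and the lactol configuration; the acetate and the methyl masks; the C1′–C(=O) bond of the seven-membered lactone, cut back to a C1′ aryl iodide and a six-membered cyclic carbonate joining the C5 oxygen to the benzylic oxygen on C6; the C2′–O diaryl ether bond (SNAr).
Feature used: on ring B the ester oxygen (on C5) is ortho to the CH2O-bearing carbon (C6), so one carbonyl carbon can bridge both oxygens; on ring A the carbon that must carry this carbonyl (C1′) is ortho to the ether oxygen (on C2′), so a C1′ carbanion reaches the carbonate carbon through a seven-membered transition state.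
Forward: ring B phthalide acetal from 2,4,5-trimethoxybenzoic acid (steps 1–5); ring A fluoro-iodo aldehyde (steps 6–7); diaryl ether (8); cyclic carbonate (9–10); depsidone ring by anionic carbonate-to-lactone acyl transfer (11); acetate and demethylation (12–13).
Stereochemistry: the single stereocentre (lactol carbon, S) is carried as the racemate, set in step 14 by catalyst-controlled dynamic kinetic allyloxycarbonylation and released in step 15 without breaking a bond to it.

Key step: step 11

Assumption: the lactol carbon of a 3-hydroxyphthalide epimerises by ring–chain tautomerism whenever acid or base is present, so it is fixed only in step 14 as a configurationally stable carbonate, and the free lactol 22 is expected to hold its configuration only under neutral aprotic handling.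

Step 1
Reactants: 1 2,4,5-trimethoxybenzoic acid
Product: 3 racemic 3,4,5,7-tetramethoxyisobenzofuran-1(3H)-one, via lactol 2 (not isolated)
Conditions: s-BuLi (2.2 equiv), TMEDA, THF, −78 °C; DMF, −78 °C → rt; aq. HCl; then MeOH, H2SO4 (cat.), 65 °C
Reagents that add atoms: N,N-dimethylformamide CN(C)C=O; methanol CO
Why: Carboxylate-directed ortho-lithiation (directed ortho metalation) is expected at the only position ortho to the lithium carboxylate, which is also activated by the neighbouring 5-methoxy group, so formylation with DMF, ring closure to the lactol and acid-catalysed pseudo-ester formation (Fischer-type acetalisation) should give the methyl acetal, whose new acetal stereocentre forms as the racemate.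

Step 2
Reactants: 3 racemic 3,4,5,7-tetramethoxyisobenzofuran-1(3H)-one
Product: 4 racemic 6-formyl-3,4,5,7-tetramethoxyisobenzofuran-1(3H)-one
Conditions: Cl2CHOMe, TiCl4, CH2Cl2, −20 → 0 °C; then H2O
Reagents that add atoms: dichloromethyl methyl ether COC(Cl)Cl; water O
Why: Rieche formylation (electrophilic aromatic substitution) can occur only at the single free ring position C6, which is activated by its two flanking methoxy groups and lies meta to the lactone carbonyl, and creates no stereocentre.

Step 3
Reactants: 4 racemic 6-formyl-3,4,5,7-tetramethoxyisobenzofuran-1(3H)-one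
Product: 6 racemic 6-formyl-4,5,7-trihydroxy-3-methoxyisobenzofuran-1(3H)-one, via tetrahydroxy lactol 5 (not isolated)
Conditions: BBr3 (6 equiv), CH2Cl2, −78 °C → rt; then MeOH, 50 °C
Reagents that add atoms: methanol CO
Why: Boron tribromide ether cleavage removes all four methyl groups, and the methanol quench should re-form the methyl pseudo-ester from the transient lactol by HBr-catalysed Fischer-type acetalisation, again as the racemate.

Step 4
Reactants: 6 racemic 6-formyl-4,5,7-trihydroxy-3-methoxyisobenzofuran-1(3H)-one
Product: 7 racemic 4,5,7-trihydroxy-6-(hydroxymethyl)-3-methoxyisobenzofuran-1(3H)-one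
Conditions: NaBH4, THF–MeOH, −10 °C, argon; then aq. HCl to pH 4
Reagents that add atoms: none
Why: Chemoselective borohydride reduction of the aryl aldehyde should leave the pseudo-ester intact, because a lactone carbonyl is not reduced by NaBH4 at this temperature and this one is further deactivated as the vinylogous carboxylate of the ortho phenoxide.

Step 5
Reactants: 7 racemic 4,5,7-trihydroxy-6-(hydroxymethyl)-3-methoxyisobenzofuran-1(3H)-one
Product: 8 racemic ring B acetonide (isopropylidene acetal across the C5 oxygen and the C6 CH2O; C4–OH and C7–OH free)
Conditions: 2,2-dimethoxypropane, pyridinium p-toluenesulfonate (cat.), acetone, rt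
Reagents that add atoms: 2,2-dimethoxypropane COC(C)(C)OC
Why: Acid-catalysed transketalisation under thermodynamic control should place the isopropylidene group on the C5 oxygen and the benzylic oxygen (six-membered 1,3-benzodioxine), since this keeps the C7 hydroxyl hydrogen-bonded to the lactone carbonyl and avoids the strained five-membered catechol ketal, leaving the C4 phenol as the only non-chelated nucleophile.

Step 6
Reactants: 9 1-fluoro-3-methoxy-5-methylbenzene
Product: 10 2-fluoro-6-methoxy-4-methylbenzaldehyde
Conditions: n-BuLi, THF, −78 °C; DMF; aq. HCl
Reagents that add atoms: N,N-dimethylformamide CN(C)C=O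
Why: Directed ortho metalation at the ring position flanked by fluorine and methoxy (the most acidic hydrogen) followed by formylation with DMF.

Step 7
Reactants: 10 2-fluoro-6-methoxy-4-methylbenzaldehyde
Product: 11 2-fluoro-3-iodo-6-methoxy-4-methylbenzaldehyde
Conditions: N-iodosuccinimide, CF3CO2H, MeCN, rt
Reagents that add atoms: N-iodosuccinimide O=C1CCC(=O)N1I
Why: Electrophilic aromatic iodination is expected para to the methoxy group (the strongest donor) at the less hindered of the two positions meta to the formyl group, as in the para-halogenation of 3-fluoroanisoles.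

Step 8
Reactants: 8 racemic ring B acetonide; 11 2-fluoro-3-iodo-6-methoxy-4-methylbenzaldehyde
Product: 13 racemic diaryl ether with C7–OMe, via diaryl ether phenol 12 (not isolated)
Conditions: Cs2CO3 (2.5 equiv), DMF, 70 °C, argon; then MeI, rt
Reagents that add atoms: iodomethane CI
Why: Nucleophilic aromatic substitution of the fluoride activated by the ortho formyl group should take place through the non-chelated C4 phenoxide (the C7 phenoxide is a hydrogen-bonded vinylogous carboxylate, as in the selective 5-O-functionalisation of 2,5-dihydroxybenzoates), and Williamson methylation in the same flask then caps the remaining C7 phenoxide.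

Step 9
Reactants: 13 racemic diaryl ether with C7–OMe
Product: 14 racemic phenol–benzylic alcohol with ring A dimethyl acetal
Conditions: MeOH, HC(OMe)3, pyridinium p-toluenesulfonate (cat.), rt → 40 °C
Reagents that add atoms: methanol CO; trimethyl orthoformate COC(OC)OC
Why: Acid-catalysed acetal exchange in methanol (transketalisation of the aryl alkyl isopropylidene ketal and orthoformate-driven dimethyl acetal formation) should unmask the C5 phenol and the benzylic alcohol and protect the ring A aldehyde for the organolithium step, while the less labile methyl pseudo-ester persists.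

Step 10
Reactants: 14 racemic phenol–benzylic alcohol with ring A dimethyl acetal
Product: 15 racemic six-membered cyclic carbonate (C5–O–C(=O)–O–CH2–C6)
Conditions: 1,1′-carbonyldiimidazole, THF, rt
Reagents that add atoms: 1,1′-carbonyldiimidazole O=C(n1ccnc1)n1ccnc1
Why: Carbonylation of the 1,3-related phenol and primary alcohol with carbonyldiimidazole (acyl imidazole formation, then intramolecular acyl substitution) can give only this six-membered cyclic carbonate, because the other neighbouring oxygen (on C7) is methylated.

Step 11
Reactants: 15 racemic six-membered cyclic carbonate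
Product: 18 racemic hydroxymethyl depsidone aldehyde, via aryllithium 16 (not isolated), via dimethyl acetal 17 (not isolated)
Conditions: n-BuLi (1.05 equiv), THF, −100 °C; AcOH, −100 → 0 °C; then 0.5 M aq. HCl, THF, 0 °C
Reagents that add atoms: water O
Why: Iodine–lithium exchange generates the aryllithium only at C1′ (the one carbon bearing iodine), this carbanion adds to the carbonate carbonyl, and the resulting ortho ester alkoxide collapses with opening of the six-membered carbonate, so that the carbonate carbon becomes the depsidone carbonyl and the benzylic oxygen is freed for the later acetylation. The closest known reaction type is the Parham cyclisation (an aryllithium from halogen–metal exchange captured by an internal carbonate, carbamate or ester), related to the remote anionic Fries O-to-C acyl transfer. The seven-membered ring closes in a 7-exo-trig mode through the new C1′–C(=O) bond, and the temporary carbonate ring is opened in the same event. No stereocentre is created and the racemic acetal centre is untouched. The step needs exchange to outrun addition of n-BuLi to a carbonyl group (secured by the aryl iodide and −100 °C) and needs the carbonate to be the only electrophile in reach of C1′ (the pseudo-ester carbonyl lies on the far side of ring B and the aldehyde is masked as its acetal). The direction of collapse is secured by ring strain, since loss of the C5 phenoxide would leave a nine-membered lactone bridging the meta-related C4 and C6 of ring B, whereas loss of the benzylic alkoxide leaves the seven-membered aryl ester, and the acidic work-up then hydrolyses the ring A acetal.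

Step 12
Reactants: 18 racemic hydroxymethyl depsidone aldehyde
Product: 19 racemic acetoxymethyl depsidone
Conditions: Ac2O, pyridine, CH2Cl2, 0 °C
Reagents that add atoms: acetic anhydride CC(=O)OC(C)=O
Why: O-Acetylation (nucleophilic acyl substitution) of the only free hydroxyl group, run without strong base so that the neighbouring aryl ester does not migrate to the benzylic oxygen.

Step 13
Reactants: 19 racemic acetoxymethyl depsidone
Product: 20 racemic galbinic acid
Conditions: BCl3 (8 equiv), CH2Cl2, −78 → −10 °C; then H2O, THF, 0 °C
Reagents that add atoms: water O
Why: Chelation-assisted BCl3 demethylation of the two aryl methyl ethers that sit ortho to a carbonyl group (on C4′ beside the aldehyde, on C7 beside the lactone), together with Lewis-acid cleavage of the methyl pseudo-ester and hydrolytic work-up, should give the free lactol as the racemate, the benzylic acetate being expected to survive on its electron-poor ring.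

Step 14
Reactants: 20 racemic galbinic acid
Product: 21 (R)-tris(allyl carbonate) of galbinic acid
Conditions: diallyl dicarbonate (4 equiv), (2S,3R)-3-isopropyl-2-phenyl-3,4-dihydro-2H-benzo[4,5]thiazolo[3,2-a]pyrimidine (10 mol %), i-Pr2NEt, CHCl3, −40 °C
Reagents that add atoms: diallyl dicarbonate C=CCOC(=O)OC(=O)OCC=C
Why: Proposed new method: under the amine base the two lactol enantiomers of 20 interconvert through the ring-opened formyl carboxylate, while the chiral N-allyloxycarbonyl isothiouronium ion formed from the catalyst and the dicarbonate should transfer its carbonate group faster to one lactol enantiomer, giving the configurationally fixed acylal carbonate as the (R)-isomer (catalyst antipode to be chosen accordingly) and carbonating the two chelated phenols without stereochemical consequence; the closest known reaction type is the isothiourea- or chiral 4-aminopyridine-catalysed acylative dynamic kinetic resolution of 3-hydroxyphthalides and related lactols with carboxylic anhydrides, here extended to a dicarbonate donor.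

Step 15
Reactants: 21 (R)-tris(allyl carbonate) of galbinic acid
Product: 22 galbinic acid, (S) at the lactol carbon
Conditions: Pd(PPh3)4 (5 mol %), Bu3SnH, AcOH, CH2Cl2, 0 °C, argon
Reagents that add atoms: none
Why: Zerovalent-palladium-catalysed deallylation (Tsuji–Trost ionisation of the three allyl carbonates, hydride transfer from tin to the allyl unit, protonolysis and loss of CO2) frees both phenols and the lactol without cleaving any bond to the lactol carbon, so the configuration set in step 14 is retained and reads (S) only because the priority order changes.

Compound list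
1 | 2,4,5-trimethoxybenzoic acid | OC(=O)c1cc(OC)c(OC)cc1OC | starting material
2 | 3-hydroxy-4,5,7-trimethoxyisobenzofuran-1(3H)-one (racemic lactol) | OC1OC(=O)c2c(OC)cc(OC)c(OC)c12 | intermediate (not isolated)
3 | 3,4,5,7-tetramethoxyisobenzofuran-1(3H)-one (racemic) | COC1OC(=O)c2c(OC)cc(OC)c(OC)c12 | intermediate
4 | 6-formyl-3,4,5,7-tetramethoxyisobenzofuran-1(3H)-one (racemic) | COC1OC(=O)c2c(OC)c(C=O)c(OC)c(OC)c12 | intermediate
5 | 6-formyl-3,4,5,7-tetrahydroxyisobenzofuran-1(3H)-one (racemic lactol) | OC1OC(=O)c2c(O)c(C=O)c(O)c(O)c12 | intermediate (not isolated)
6 | 6-formyl-4,5,7-trihydroxy-3-methoxyisobenzofuran-1(3H)-one (racemic) | COC1OC(=O)c2c(O)c(C=O)c(O)c(O)c12 | intermediate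
7 | 4,5,7-trihydroxy-6-(hydroxymethyl)-3-methoxyisobenzofuran-1(3H)-one (racemic) | COC1OC(=O)c2c(O)c(CO)c(O)c(O)c12 | intermediate
8 | 4,7-dihydroxy-3-methoxyisobenzofuran-1(3H)-one carrying a 2,2-dimethyl-4H-1,3-dioxine ring fused at C5–C6 (ring oxygen on C5; ring CH2 on C6); racemic | COC1OC(=O)c2c(O)c3COC(C)(C)Oc3c(O)c12 | intermediate
9 | 1-fluoro-3-methoxy-5-methylbenzene | COc1cc(C)cc(F)c1 | starting material
10 | 2-fluoro-6-methoxy-4-methylbenzaldehyde | COc1cc(C)cc(F)c1C=O | intermediate
11 | 2-fluoro-3-iodo-6-methoxy-4-methylbenzaldehyde | COc1cc(C)c(I)c(F)c1C=O | intermediate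
12 | compound 8 whose C4 oxygen carries a 2-formyl-6-iodo-3-methoxy-5-methylphenyl group; C7–OH free; racemic | COC1OC(=O)c2c(O)c3COC(C)(C)Oc3c(Oc3c(C=O)c(OC)cc(C)c3I)c12 | intermediate (not isolated)
13 | compound 12 with the C7 hydroxyl methylated; racemic | COC1OC(=O)c2c(OC)c3COC(C)(C)Oc3c(Oc3c(C=O)c(OC)cc(C)c3I)c12 | intermediate
14 | 4-[2-(dimethoxymethyl)-6-iodo-3-methoxy-5-methylphenoxy]-5-hydroxy-6-(hydroxymethyl)-3,7-dimethoxyisobenzofuran-1(3H)-one (racemic) | COC1OC(=O)c2c(OC)c(CO)c(O)c(Oc3c(C(OC)OC)c(OC)cc(C)c3I)c12 | intermediate
15 | cyclic carbonate of 14: the C5 oxygen and the C6 CH2O are bridged by C=O (4H-1,3-dioxin-2-one ring fused at C5–C6); racemic | COC1OC(=O)c2c(OC)c3COC(=O)Oc3c(Oc3c(C(OC)OC)c(OC)cc(C)c3I)c12 | intermediate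
16 | compound 15 with lithium in place of iodine (aryllithium at C1′); racemic | COC1OC(=O)c2c(OC)c3COC(=O)Oc3c(Oc3c(C(OC)OC)c(OC)cc(C)c3[Li])c12 | intermediate (not isolated)
17 | depsidone (C1′–C(=O)–O–C5 and C2′–O–C4) with CH(OMe)2 on C3′, OMe on C4′, CH3 on C6′, CH2OH on C6, OMe on C7 and the 3-methoxy γ-lactone; racemic | COC1OC(=O)c2c(OC)c(CO)c3OC(=O)c4c(C)cc(OC)c(C(OC)OC)c4Oc3c12 | intermediate (not isolated)
18 | compound 17 with the free aldehyde on C3′; racemic | COC1OC(=O)c2c(OC)c(CO)c3OC(=O)c4c(C)cc(OC)c(C=O)c4Oc3c12 | intermediate
19 | compound 18 with CH2OAc on C6; racemic | COC1OC(=O)c2c(OC)c(COC(C)=O)c3OC(=O)c4c(C)cc(OC)c(C=O)c4Oc3c12 | intermediate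
20 | racemic galbinic acid (depsidone with CHO on C3′, OH on C4′, CH3 on C6′, CH2OAc on C6, OH on C7 and the 3-hydroxy γ-lactone) | CC(=O)OCc1c(O)c2c(c3c1OC(=O)c1c(C)cc(O)c(C=O)c1O3)C(O)OC2=O | intermediate
21 | galbinic acid tris(allyl carbonate) on the C4′ oxygen, the C7 oxygen and the lactol oxygen; (R) at the acylal carbon (same spatial arrangement as the (S)-lactol of 22) | CC(=O)OCc1c(OC(=O)OCC=C)c2c(c3c1OC(=O)c1c(C)cc(OC(=O)OCC=C)c(C=O)c1O3)[C@@H](OC(=O)OCC=C)OC2=O | intermediate
22 | galbinic acid, (S) at the lactol carbon | CC(=O)OCc1c(O)c2c(c3c1OC(=O)c1c(C)cc(O)c(C=O)c1O3)[C@@H](O)OC2=O | target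

Total steps: 15. Longest linear sequence: 13 steps (steps 1–5 and 8–15 from compound 1); ring A is made in two steps (6–7) and joined in step 8.

Steps most likely to fail

Step 14 (carries the new-method label). What may go wrong: insufficient discrimination between the lactol enantiomers, lactol epimerisation too slow relative to carbonate transfer (a plain kinetic resolution), or allyloxycarbonylation of the ring-opened carboxylate to a normal allyl ester. Fallback with known chemistry: starting from 20, exhaustive allyloxycarbonylation with diallyl dicarbonate and achiral 4-(dimethylamino)pyridine gives the racemic tris(allyl carbonate) F1, whose enantiomers are separated by preparative chromatography on a chiral stationary phase; the (R)-enantiomer is 21, where the route resumes, and the (S)-tris(allyl carbonate) F2 is set aside.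

Step 11. What may go wrong: addition of n-BuLi to the carbonate or pseudo-ester carbonyl before the exchange, quenching of the aryllithium by proton transfer (for example from the acetal C3–H), or opening of the new aryl ester by the liberated benzylic alkoxide. Fallback: starting from 14 (before the carbonate is made), a palladium-catalysed carbonylative lactonisation (Pd(OAc)2, 4,5-bis(diphenylphosphino)-9,9-dimethylxanthene, CO at 1 atm, Et3N, toluene, 80 °C) inserts CO into the C1′–I bond and lets the C5 phenol capture the acylpalladium, giving 17 directly; the acidic work-up of step 11 then delivers 18, where the route resumes; no compound outside the list is formed (F0).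

Step 9. What may go wrong: solvolysis of the ortho-hydroxybenzylic alcohol to its methyl ether in acidic methanol, or acetal exchange at the pseudo-ester. Fallback: starting from 13, the acetonide is removed in water-containing medium (80% aqueous acetic acid, 40 °C) to give the racemic aldehyde diol F3; carbonyldiimidazole in THF then ties up the benzylic oxygen as the racemic aldehyde cyclic carbonate F4, and only then is the aldehyde converted into its dimethyl acetal (HC(OMe)3, pyridinium p-toluenesulfonate), which gives 15, where the route resumes.

Further compounds
F1 | step 14 | racemic galbinic acid tris(allyl carbonate) (racemate of 21) | CC(=O)OCc1c(OC(=O)OCC=C)c2c(c3c1OC(=O)c1c(C)cc(OC(=O)OCC=C)c(C=O)c1O3)C(OC(=O)OCC=C)OC2=O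
F2 | step 14 | (S)-tris(allyl carbonate) of galbinic acid (enantiomer of 21) | CC(=O)OCc1c(OC(=O)OCC=C)c2c(c3c1OC(=O)c1c(C)cc(OC(=O)OCC=C)c(C=O)c1O3)[C@H](OC(=O)OCC=C)OC2=O
F0 | step 11 | none | none
F3 | step 9 | 4-(2-formyl-6-iodo-3-methoxy-5-methylphenoxy)-5-hydroxy-6-(hydroxymethyl)-3,7-dimethoxyisobenzofuran-1(3H)-one (racemic) | COC1OC(=O)c2c(OC)c(CO)c(O)c(Oc3c(C=O)c(OC)cc(C)c3I)c12
F4 | step 9 | cyclic carbonate of F3 (C5 oxygen and C6 CH2O bridged by C=O; racemic) | COC1OC(=O)c2c(OC)c3COC(=O)Oc3c(Oc3c(C=O)c(OC)cc(C)c3I)c12
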